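**Retrosynthetic overview**
1. Last bond: C4(upper)–C6(lower). The epioritin ring-A quinone methide 13 (from 4β-benzyl thioether 12, AgBF4 and a hindered pyridine) is captured by free-phenolic ent-oritin-4α-ol 8, anti to the axial 3-OH, to give 14.
2. Both halves come from one monomer, 8. Its ring C is reopened to the ring-B quinone methide and reclosed with inversion at C2 to give the 2,3-cis diol teracacidin 10 (C3 and C4 untouched), which is thiolysed to 12.
3. 8 comes from (2S,3S)-dihydroflavonol 7 by catalyst-controlled 3,4-cis transfer hydrogenation. Ring C of 7 is closed by attack of the 2'-phenol oxygen on the β-carbon of enantioenriched chalcone epoxide 5 (from chalcone 4, from 1 via 2, plus 3).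
4. Ring order: rings A and B are bought; ring C of the lower (2,3-trans) unit first (step 4); ring C of the upper (2,3-cis) unit second, by reopening and reclosure (step 6); then the interflavanyl bond (step 8).

**Assumption:** the SMILES is read as upper unit (2R,3R,4S) and lower unit (2S,3R,4R); 4-(methoxymethoxy)benzaldehyde is taken as a catalogue chemical.

**Route**

Step 1
Reactants: 1 2',3',4'-trihydroxyacetophenone (gallacetophenone)
Product: 2 2',3',4'-tris(methoxymethoxy)acetophenone
Conditions: NaH (3.4 equiv), MOMCl (3.6 equiv), DMF, 0 °C → rt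
Reagents that add atoms: chloromethyl methyl ether, COCCl
Why: Williamson-type O-alkylation (MOM protection) of all three phenoxides, the chelated 2'-OH included once NaH has removed its proton; no stereocenter is formed.

Step 2
Reactants: 2 2',3',4'-tris(methoxymethoxy)acetophenone; 3 4-(methoxymethoxy)benzaldehyde
Product: 4 (E)-3-[4-(methoxymethoxy)phenyl]-1-[2,3,4-tris(methoxymethoxy)phenyl]prop-2-en-1-one
Conditions: KOH, EtOH–H2O, rt, 24 h
Reagents that add atoms: none
Why: Claisen–Schmidt aldol condensation of the methyl ketone enolate with the non-enolisable aldehyde, then E1cB dehydration to the thermodynamically favoured (E)-enone; MOM ethers are stable to base.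

Step 3
Reactants: 4 the (E)-chalcone
Product: 5 [(2S,3R)-3-[4-(methoxymethoxy)phenyl]oxiran-2-yl][2,3,4-tris(methoxymethoxy)phenyl]methanone (the (αS,βR)-trans-epoxide)
Conditions: poly-D-leucine (cat.), urea–H2O2 (1.5 equiv), DBU, THF, rt
Reagents that add atoms: urea–hydrogen peroxide adduct, OO.NC(N)=O
Why: Juliá–Colonna asymmetric nucleophilic (Weitz–Scheffer) epoxidation, in which the helical poly-D-leucine delivers the peroxide oxygen to one enone face and gives the (αS,βR)-epoxide, the mirror image of the (αR,βS)-epoxide obtained with poly-L-leucine; the α-carbon set here becomes C3 of both flavan units.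

Step 4
Reactants: 5 the (αS,βR)-epoxide
Product: 7 (2S,3S)-3,7,8-trihydroxy-2-(4-hydroxyphenyl)chroman-4-one (2,3-trans-dihydroflavonol), via tetrahydroxychalcone epoxide 6 (not isolated)
Conditions: HCl (3 M), MeOH, 55 °C, 1 h; trans isomer crystallised
Reagents that add atoms: none
Why: Acid removes the four MOM acetals and the freed 2'-OH opens the protonated epoxide 6-endo at the benzylic β-carbon with inversion (acid-mediated chalcone-epoxide cyclization, forming the same O1–C2 bond that chalcone isomerase makes), so Cα (S) is carried over unchanged as C3 and C2 becomes S, any SN1 leakage being funnelled to the diequatorial 2,3-trans isomer under the equilibrating conditions.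

Step 5
Reactants: 7 the (2S,3S)-dihydroflavonol
Product: 8 ent-oritin-4α-ol = (2S,3R,4R)-2-(4-hydroxyphenyl)chromane-3,4,7,8-tetrol (2,3-trans-3,4-cis)
Conditions: RuCl[(S,S)-TsDPEN](p-cymene) (2 mol %), HCO2Na (5 equiv), degassed H2O–MeOH, 40 °C, Ar
Reagents that add atoms: none
Why: Noyori–Ikariya asymmetric transfer hydrogenation (a dihydroflavonol 4-reductase mimic), in which the (S,S)-catalyst delivers hydride to the C4 face that gives the 4α-OH (the sense that turns 4-chromanone into (S)-chroman-4-ol, here named 4R), which is also the face anti to the 3-OH of the major (3S) enantiomer, so the matched pair gives the 3,4-cis diol and the minor enantiomer is left behind or ends as a separable diastereomer.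

Step 6
Reactants: 8 ent-oritin-4α-ol
Product: 10 teracacidin = (2R,3R,4R)-2-(4-hydroxyphenyl)chromane-3,4,7,8-tetrol (2,3-cis-3,4-cis), via ring-opened quinone methide 9 (not isolated)
Conditions: degassed aq. NaHCO3/Na2CO3 buffer (pH 9.5), Ar, 50 °C, 8 h; then pH 5, Sephadex LH-20 (EtOH); 8 recovered
Reagents that add atoms: none
Why: Base-mediated C2 epimerization of a 4'-hydroxyflavan (the reaction that interconverts epicatechin and ent-catechin), in which the 4'-phenoxide expels the ring-A phenoxide to give quinone methide 9 and oxa-Michael reclosure on either face of C2 equilibrates 8 with its 2,3-cis epimer 10 (estimated 2–3:1 in favour of 8, which is recovered and used in step 8), C3 and C4 being untouched.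

Step 7
Reactants: 10 teracacidin
Product: 12 4β-benzylsulfanylepioritin = (2R,3S,4S)-4-(benzylsulfanyl)-2-(4-hydroxyphenyl)chromane-3,7,8-triol, via epioritin C4 carbocation 11 (not isolated)
Conditions: BnSH (10 equiv), HCl (0.2 M in 1,4-dioxane), 40 °C, Ar
Reagents that add atoms: phenylmethanethiol, SCc1ccccc1
Why: SN1 thiolysis of a flavan-3,4-diol, in which acid ionises the benzylic 4-OH to cation 11 (stabilised by O1 and the para 7-OH) and the thiol adds from the β-face, trans to the axial 3-OH, to give the 3,4-trans (4β) thioether without touching C2 or C3.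

Step 8
Reactants: 12 4β-benzylsulfanylepioritin; 8 ent-oritin-4α-ol (4 equiv, excess recovered)
Product: 14 target, via ring-A quinone methide 13 (not isolated)
Conditions: AgBF4 (2.5 equiv), 2,6-di-tert-butyl-4-methylpyridine (1.5 equiv), THF, 0 °C, Ar, dark; Sephadex LH-20 then preparative HPLC
Reagents that add atoms: none
Why: Proposed new method: Ag+ binds the sulfur of 12 and, pushed by the para 7-OH whose proton goes to the hindered, non-coordinating pyridine, benzylthiolate leaves in a 1,6-elimination that gives the neutral ring-A para-quinone methide 13 without any free HBF4, so the acid-labile axial 4-OH of 8 and of the product is not ionised; C6 of 8 (ortho to its 7-OH, para to O1) then adds to C4 of 13 in a 1,6-conjugate (vinylogous Friedel–Crafts) addition from the face anti to the axial 3-OH, which re-aromatises ring A and sets the new C4 stereocenter as S (4β); the closest known reaction types are the AgBF4-promoted coupling of 4-benzylsulfanylflavan-3-ols with phenolic flavanyl nucleophiles and the quinone methide cleavage of flavan-4-yl thioethers with capture by phenols, both of which mimic the C4-electrophile condensation of proanthocyanidin biosynthesis.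

**Compound list**
1 | 2',3',4'-trihydroxyacetophenone (gallacetophenone) | CC(=O)c1ccc(O)c(O)c1O | starting material
2 | 2',3',4'-tris(methoxymethoxy)acetophenone | CC(=O)c1ccc(OCOC)c(OCOC)c1OCOC | intermediate
3 | 4-(methoxymethoxy)benzaldehyde | COCOc1ccc(C=O)cc1 | starting material
4 | (E)-3-[4-(methoxymethoxy)phenyl]-1-[2,3,4-tris(methoxymethoxy)phenyl]prop-2-en-1-one | COCOc1ccc(/C=C/C(=O)c2ccc(OCOC)c(OCOC)c2OCOC)cc1 | intermediate
5 | [(2S,3R)-3-[4-(methoxymethoxy)phenyl]oxiran-2-yl][2,3,4-tris(methoxymethoxy)phenyl]methanone | O=C(c1ccc(OCOC)c(OCOC)c1OCOC)[C@H]1O[C@@H]1c1ccc(OCOC)cc1 | intermediate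
6 | [(2S,3R)-3-(4-hydroxyphenyl)oxiran-2-yl](2,3,4-trihydroxyphenyl)methanone | O=C(c1ccc(O)c(O)c1O)[C@H]1O[C@@H]1c1ccc(O)cc1 | intermediate (not isolated)
7 | (2S,3S)-3,7,8-trihydroxy-2-(4-hydroxyphenyl)chroman-4-one | Oc1ccc2c(c1O)O[C@@H](c1ccc(O)cc1)[C@H](O)C2=O | intermediate
8 | ent-oritin-4α-ol, (2S,3R,4R)-2-(4-hydroxyphenyl)chromane-3,4,7,8-tetrol | Oc1ccc2c(c1O)O[C@@H](c1ccc(O)cc1)[C@H](O)[C@@H]2O | intermediate
9 | 4-[(2S,3R)-2,3-dihydroxy-3-(2,3,4-trihydroxyphenyl)propylidene]cyclohexa-2,5-dien-1-one (ring-opened quinone methide) | O=C1C=CC(=C[C@H](O)[C@H](O)c2ccc(O)c(O)c2O)C=C1 | intermediate (not isolated)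
10 | teracacidin, (2R,3R,4R)-2-(4-hydroxyphenyl)chromane-3,4,7,8-tetrol | Oc1ccc2c(c1O)O[C@H](c1ccc(O)cc1)[C@H](O)[C@@H]2O | intermediate
11 | (2R,3R)-3,7,8-trihydroxy-2-(4-hydroxyphenyl)chroman-4-ylium (epioritin C4 carbocation) | Oc1ccc2c(c1O)O[C@H](c1ccc(O)cc1)[C@H](O)[CH+]2 | intermediate (not isolated)
12 | 4β-benzylsulfanylepioritin, (2R,3S,4S)-4-(benzylsulfanyl)-2-(4-hydroxyphenyl)chromane-3,7,8-triol | Oc1ccc2c(c1O)O[C@H](c1ccc(O)cc1)[C@H](O)[C@H]2SCc1ccccc1 | intermediate
13 | epioritin ring-A para-quinone methide, (2R,3R)-3,8-dihydroxy-2-(4-hydroxyphenyl)-2,3-dihydro-7H-chromen-7-one | OC1=C2O[C@H](c3ccc(O)cc3)[C@H](O)C=C2C=CC1=O | intermediate (not isolated)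
14 | (2R,3R,4S)-2-(4-hydroxyphenyl)-4-[(2S,3R,4R)-3,4,7,8-tetrahydroxy-2-(4-hydroxyphenyl)chroman-6-yl]chromane-3,7,8-triol | Oc1ccc([C@H]2Oc3c(ccc(O)c3O)[C@H](c3cc4c(c(O)c3O)O[C@@H](c3ccc(O)cc3)[C@H](O)[C@@H]4O)[C@H]2O)cc1 | target

**Step count**
Total steps: 8. Longest linear sequence: 8 (compound 8 is used twice, as the source of 10 and as the nucleophile in step 8).

**Three steps most likely to fail, with fallbacks**

Step 8 is the most exposed. Free-phenol coupling can give low conversion, O-linked ethers (which the buffered medium does not re-ionise), the 4→5 regioisomer, or oxidation of the pyrogallol-type rings by Ag+. The fallback sets out from 12 and 8 and couples them with the phenols masked. Only the phenolic hydroxyls of each are benzylated (BnBr, K2CO3, DMF, 0 °C) to give 7,8,4'-tri-O-benzyl-4β-benzylsulfanylepioritin F1 and 7,8,4'-tri-O-benzyl-ent-oritin-4α-ol F2. These are joined with AgBF4 in CH2Cl2–THF at −20 °C to the hexa-O-benzyl dimer F3. The six benzyl ethers are then removed by hydrogenolysis (H2, Pd(OH)2/C, EtOAc–MeOH, stopped as soon as the ethers are gone to spare the benzylic 4-OH), which comes back to the route at 14.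

Step 6 is thermodynamically uphill and runs a pyrogallol-type ring at pH 9.5, so low conversion or oxidative loss is possible. The fallback sets out from 7 and moves the C2 inversion to the ketone oxidation level, where ring A is deactivated towards oxidation and there is no labile 4-OH. Heating 7 in degassed aqueous ethanol at 90 °C equilibrates it through the same quinone methide pathway with (2R,3S)-2,3-cis-3,7,8-trihydroxy-2-(4-hydroxyphenyl)chroman-4-one F4 (also the minor isomer of step 4; roughly one tenth at equilibrium, 7 recycled). Transfer hydrogenation of F4 with the same RuCl[(S,S)-TsDPEN](p-cymene)/HCO2Na system adds hydride anti to both the 2-aryl and the 3-OH and comes back to the route at 10.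

Step 5 may stall because the electron-rich, unprotected polyphenolic α-hydroxy ketone is a slow substrate and catechol-type groups may bind ruthenium. The fallback sets out from 7 and replaces catalyst control by substrate control plus equilibration. NaBH4 in EtOH at 0 °C gives, by axial hydride attack, the 3,4-trans diol ent-oritin-4β-ol F5. Its C4 is then epimerised through the benzylic carbocation by solvolysis in dilute aqueous AcOH (pH 3–4, 40 °C), and the 3,4-cis (axial 4α-OH) isomer is separated from the equilibrium mixture, which comes back to the route at 8.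

**Further compounds**
F1 | step 8 | 7,8,4'-tri-O-benzyl-4β-benzylsulfanylepioritin, (2R,3S,4S)-7,8-bis(benzyloxy)-2-[4-(benzyloxy)phenyl]-4-(benzylsulfanyl)chroman-3-ol | O(Cc1ccccc1)c1ccc2c(c1OCc1ccccc1)O[C@H](c1ccc(OCc3ccccc3)cc1)[C@H](O)[C@H]2SCc1ccccc1
F2 | step 8 | 7,8,4'-tri-O-benzyl-ent-oritin-4α-ol, (2S,3R,4R)-7,8-bis(benzyloxy)-2-[4-(benzyloxy)phenyl]chromane-3,4-diol | O(Cc1ccccc1)c1ccc2c(c1OCc1ccccc1)O[C@@H](c1ccc(OCc3ccccc3)cc1)[C@H](O)[C@@H]2O
F3 | step 8 | hexa-O-benzyl ether of 14 (all six phenolic hydroxyls benzylated) | O(Cc5ccccc5)c1ccc([C@H]2Oc3c(ccc(OCc5ccccc5)c3OCc3ccccc3)[C@H](c3cc4c(c(OCc5ccccc5)c3OCc3ccccc3)O[C@@H](c3ccc(OCc5ccccc5)cc3)[C@H](O)[C@@H]4O)[C@H]2O)cc1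
F4 | step 6 | (2R,3S)-3,7,8-trihydroxy-2-(4-hydroxyphenyl)chroman-4-one (2,3-cis-dihydroflavonol) | Oc1ccc2c(c1O)O[C@H](c1ccc(O)cc1)[C@H](O)C2=O
F5 | step 5 | ent-oritin-4β-ol, (2S,3R,4S)-2-(4-hydroxyphenyl)chromane-3,4,7,8-tetrol | Oc1ccc2c(c1O)O[C@@H](c1ccc(O)cc1)[C@H](O)[C@H]2O
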